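The five-membered ring (C1–C5) is read as 3-methylcyclopent-2-enone. Carbinol carbon C4 is the carbonyl, quaternary C1 is its β-carbon and ring-fusion C5 is its α-carbon. The key step uses this pattern to join three components in one flask. A chiral copper–carbene catalyst transfers a 1-silylvinyl group (C10) to C1, the resulting enolate takes up a ketal-masked C6–C8 aldehyde at C5, and elimination leaves C5 trigonal. The precursors are the enone, a 1-silylvinylalane and a dioxolane aldehyde. C1 then relays C4 and C5, a hydroxyl-directed reduction sets C6, Felkin addition sets C10, and metathesis (C8=C9) closes the seven-membered ring.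

Key step: step 3

Numbering used for all compounds: C1 quaternary (CH3), C2, C3, C4 (OH, i-Pr), C5 fusion CH, C6 (aroyloxy), C7, C8 (CH3)=C9, C10 (isovaleryloxy). The target is 1S,4S,5S,6R,10S. The C1 methyl, i-Pr, O6 and O10 lie on one face; H5 and the C4 hydroxyl lie on the other (trans ring fusion).

Remark on the chemistry: H and B add syn, so attack on the E-alkylidene from the C10 face places H5 correctly but gives the 6S carbinol, the epimer of the target. C6 is therefore taken through the ketone and re-set by internally delivered hydride, which also makes the E/Z outcome of step 3 harmless.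

Remark on the chemistry: the 1-silylvinyl group is hydroborated faster than the crowded C5=C6 bond. It is therefore used as the tether that carries boron to C6, and is then converted into the vinyl group by Peterson elimination.

Step 1
Reactants: 1 ethyl (2-methyl-1,3-dioxolan-2-yl)acetate
Product: 3 (2-methyl-1,3-dioxolan-2-yl)acetaldehyde, via aluminium hemiacetal 2 (not isolated)
Conditions: (i-Bu)2AlH (1.05 equiv), CH2Cl2, −78 °C; MeOH, then aq. KNaC4H4O6 (tartrate)
Reagents that add atoms: none
Why: Partial ester reduction: at −78 °C (i-Bu)2AlH adds once and hemiacetal 2 survives until work-up, so the aldehyde is released without over-reduction and without acid that could touch the dioxolane.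

Step 2
Reactants: 4 trimethylsilylacetylene
Product: 5 diisobutyl[1-(trimethylsilyl)vinyl]alane (used as its solution)
Conditions: (i-Bu)2AlH (1.0 equiv), hexane/THF, 55 °C
Reagents that add atoms: diisobutylaluminium hydride, CC(C)C[AlH]CC(C)C
Why: Thermal syn hydroalumination of a silylacetylene places aluminium on the silicon-bearing carbon, where silicon stabilises the C–Al bond, so the geminal 1-silylvinyl alane should form regioselectively.

Step 3
Reactants: 6 3-methylcyclopent-2-en-1-one; 5 diisobutyl[1-(trimethylsilyl)vinyl]alane; 3 (2-methyl-1,3-dioxolan-2-yl)acetaldehyde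
Product: 11 (2E,3S)-3-methyl-2-[2-(2-methyl-1,3-dioxolan-2-yl)ethylidene]-3-[1-(trimethylsilyl)vinyl]cyclopentan-1-one, via aluminium enolate 7 (not isolated), via lithium aluminate enolate 8 (not isolated), via aldol adduct 9 (not isolated), via mesylate 10 (not isolated)
Conditions: Cu(OTf)2 (5 mol %), chiral sulfonate-bearing 4,5-diphenylimidazolinium salt (5 mol %, carbene released with Ag2O), 5 (1.2 equiv), THF, 4 °C; MeLi (1.2 equiv), −78 °C; 3 (1.5 equiv), −78 °C; MsCl, −78 → 0 °C; DBU, 0 °C
Reagents that add atoms: none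
Why: The alane passes its sp2 carbon to the carbene-bound monovalent copper centre, the alkenylcopper adds to β-carbon C1 of 6, and aluminium takes the enolate oxygen to give 7 (C1–C10 formed). MeLi converts 7 into the more nucleophilic aluminate 8, which attacks aldehyde 3 through C5 (C5–C6 formed), and O-mesylation followed by E1cB elimination with DBU removes the aldol oxygen. The closest known reaction types are the copper–carbene-catalysed enantioselective conjugate addition of silyl-substituted alkenylalanes to β-substituted cyclopentenones and the tandem conjugate addition–aldol–dehydration sequence; no ring is closed. The single lasting stereocentre, quaternary C1 (S), is set by the chiral carbene ligand, whose enantiomer is chosen for the enone face leading to S, while the C5 and C6 centres of 9 are erased again. The step needs 1,4- over 1,2-addition and alkenyl over isobutyl transfer, which copper and the faster-migrating sp2 carbon secure, and C5 over C3 regiochemistry, which holds because the addition itself generates the enolate at C4=C5 and it is never allowed to equilibrate. The E isomer (C7 anti to the carbonyl) is drawn as the expected product of the elimination, and any Z isomer converges with it once C6 becomes a ketone in step 7.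

Step 4
Reactants: 11 (2E,3S)-alkylidene cyclopentanone
Product: 12 (1S,2E,3S)-1-isopropyl-3-methyl-2-[2-(2-methyl-1,3-dioxolan-2-yl)ethylidene]-3-[1-(trimethylsilyl)vinyl]cyclopentan-1-ol (target numbering 1S,4S; OH cis to C10, i-Pr cis to the C1 methyl)
Conditions: CeCl3 (anhydrous, 2 equiv), i-PrMgCl (2 equiv), THF, −78 → −20 °C
Reagents that add atoms: isopropylmagnesium chloride, CC(C)[Mg]Cl
Why: Organocerium 1,2-addition to an enone: weakly basic i-PrCeCl2 avoids enolisation, hydride transfer and 1,4-attack, and because C5 is trigonal the only facial bias comes from C1, whose bulky 1-silylvinyl group blocks its own face, so isopropyl should enter cis to the C1 methyl and leave the hydroxyl cis to C10 (4S).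

Step 5
Reactants: 12 tertiary allylic alcohol
Product: 14 (1S,2S,3S)-2-[(1S)-1-hydroxy-2-(2-methyl-1,3-dioxolan-2-yl)ethyl]-3-[2-hydroxy-1-(trimethylsilyl)ethyl]-1-isopropyl-3-methylcyclopentan-1-ol, via borinane 13 (not isolated)
Conditions: BH3·THF (2.5 equiv), THF, 0 → 40 °C; aq. NaOH, H2O2, 0 °C → rt
Reagents that add atoms: hydrogen peroxide, OO
Why: Cyclic hydroboration of a 1,4-diene: BH3 adds first to the exposed CH2 terminus of the vinylsilane, and the primary alkylborane so formed, held on the C10 face, reaches C5=C6 to close borinane 13, which places H on C5 cis to C10 (5S, the trans-fusion relationship) and boron on the less substituted C6, oxidation with retention then giving the 6S alcohol that steps 7 and 8 correct (the silyl-bearing C10 centre is transient and left undefined).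

Step 6
Reactants: 14 triol
Product: 15 (1S,2S,3R)-2-[(1S)-1-hydroxy-2-(2-methyl-1,3-dioxolan-2-yl)ethyl]-1-isopropyl-3-methyl-3-vinylcyclopentan-1-ol
Conditions: KH (4 equiv), THF, 0 °C → rt
Reagents that add atoms: none
Why: Base-induced Peterson elimination of the β-hydroxysilane (syn loss of Me3SiOK) unmasks the C10 vinyl group without acid, so the ketal and the tertiary alcohol are untouched and no stereocentre of the target is involved.

Step 7
Reactants: 15 vinyl diol (6S)
Product: 16 1-[(1R,2S,5R)-2-hydroxy-2-isopropyl-5-methyl-5-vinylcyclopentyl]-2-(2-methyl-1,3-dioxolan-2-yl)ethan-1-one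
Conditions: Dess–Martin periodinane, NaHCO3, CH2Cl2, 0 °C → rt
Reagents that add atoms: none
Why: Dess–Martin oxidation converts the only secondary alcohol into the C6 ketone under buffered conditions that should neither epimerise C5 nor trigger retro-aldol cleavage, and it erases the unwanted C6 configuration whatever the alkene geometry was.

Step 8
Reactants: 16 β-hydroxy ketone
Product: 18 (1S,2S,3R)-2-[(1R)-1-hydroxy-2-(2-methyl-1,3-dioxolan-2-yl)ethyl]-1-isopropyl-3-methyl-3-vinylcyclopentan-1-ol, via alkoxyborohydride 17 (not isolated)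
Conditions: Me4NBH(OAc)3 (5 equiv), MeCN/AcOH, −30 → −20 °C
Reagents that add atoms: none
Why: Saksena–Evans hydroxyl-directed reduction: the C4 hydroxyl displaces an acetate on boron and 17 delivers hydride internally through a chair in which C7 lies equatorial, away from the axial isopropyl group, so the carbonyl is attacked from the hydroxyl side and the 4,6-anti diol (6R) should result.

Step 9
Reactants: 19 4-hydroxybenzoic acid
Product: 21 4-(tert-butyldimethylsilyloxy)benzoic acid, via bis-silyl derivative 20 (not isolated)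
Conditions: TBSCl (2.3 equiv), imidazole, DMF, rt; AcOH/THF/H2O, rt
Reagents that add atoms: tert-butyldimethylsilyl chloride, CC(C)(C)[Si](C)(C)Cl
Why: Exhaustive silylation followed by selective hydrolysis of the far more labile silyl ester leaves the phenol as an aryl silyl ether that tolerates the later Grignard, acid, titanium and ruthenium steps.

Step 10
Reactants: 18 anti diol (6R); 21 4-(tert-butyldimethylsilyloxy)benzoic acid
Product: 22 (1R)-1-[(1S,2S,5R)-2-hydroxy-2-isopropyl-5-methyl-5-vinylcyclopentyl]-2-(2-methyl-1,3-dioxolan-2-yl)ethyl 4-(tert-butyldimethylsilyloxy)benzoate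
Conditions: DCC, DMAP, CH2Cl2, rt → 40 °C
Reagents that add atoms: none
Why: Steglich esterification acylates the only secondary hydroxyl with retention at C6, the tertiary C4 hydroxyl being too hindered to compete.

Step 11
Reactants: 22 C6 aroate with C1 vinyl group
Product: 24 (1R)-1-[(1S,2S,5S)-5-formyl-2-hydroxy-2-isopropyl-5-methylcyclopentyl]-2-(2-methyl-1,3-dioxolan-2-yl)ethyl 4-(tert-butyldimethylsilyloxy)benzoate, via secondary ozonide 23 (not isolated)
Conditions: O3, CH2Cl2, −78 °C; Me2S, −78 °C → rt
Reagents that add atoms: ozone, [O-][O+]=O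
Why: Ozonolysis with reductive work-up cleaves the only alkene to the non-enolisable C10 aldehyde, the ester-deactivated arene reacting far more slowly than the vinyl group.

Step 12
Reactants: 24 C10 aldehyde
Product: 25 (1R)-1-{(1S,2S,5S)-2-hydroxy-5-[(1S)-1-hydroxyprop-2-en-1-yl]-2-isopropyl-5-methylcyclopentyl}-2-(2-methyl-1,3-dioxolan-2-yl)ethyl 4-(tert-butyldimethylsilyloxy)benzoate
Conditions: CH2=CHMgBr (3 equiv), THF, −78 °C; aq. NH4Cl
Reagents that add atoms: vinylmagnesium bromide, C=C[Mg]Br
Why: Grignard addition under Felkin–Anh control (C5 as the large group anti to the nucleophile, carbonyl oxygen beside ring C2, attack past the methyl group), reinforced by the C4 magnesium alkoxide holding the carbonyl oxygen, should give the 10S allylic alcohol, and at −78 °C the aldehyde outruns the hindered aryl ester.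

Step 13
Reactants: 25 10S allylic alcohol
Product: 26 C10 isovalerate of 25 (1S,4S,5S,6R,10S)
Conditions: isovaleryl chloride, pyridine, DMAP (cat.), CH2Cl2, 0 °C → rt
Reagents that add atoms: 3-methylbutanoyl chloride, CC(C)CC(=O)Cl
Why: DMAP-catalysed acylation of the only secondary hydroxyl proceeds with retention at C10, the tertiary C4 hydroxyl being inert under these conditions.

Step 14
Reactants: 26 diester ketal
Product: 27 C8 methyl ketone (dioxolane of 26 replaced by C=O)
Conditions: PPTS, acetone/H2O, 50 °C
Reagents that add atoms: water, O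
Why: Mild acid-catalysed ketal hydrolysis frees the C8 ketone under conditions that the esters, the aryl silyl ether and the no longer allylic tertiary alcohol tolerate and that do not eliminate the β-aroyloxy group.

Step 15
Reactants: 27 β-aroyloxy methyl ketone
Product: 28 diene (C8 carries CH3 and =CH2; C10 carries CH=CH2)
Conditions: Zn, CH2Br2, TiCl4, THF/CH2Cl2, 0 °C → rt
Reagents that add atoms: dibromomethane, BrCBr
Why: Lombardo methylenation: the non-basic gem-dizinc/titanium reagent methylenates ketones but not esters, so C8 is converted without the E1cB loss of the C6 ester that a phosphorus ylide would provoke.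

Step 16
Reactants: 28 diene
Product: 29 O-silylated target (hydroazulene with C8=C9)
Conditions: second-generation Grubbs catalyst RuCl2(=CHPh)(SIMes)(PCy3) (5–10 mol %), toluene (high dilution), 80 °C
Reagents that add atoms: none
Why: Ring-closing metathesis: the catalyst loads on the monosubstituted C9 vinyl group and closes onto the 1,1-disubstituted C8 alkene, the trans-disposed chains on C1 and C5 being pre-organised for a seven-membered ring whose trisubstituted C8=C9 bond can only be cis within the ring, and no stereocentre is touched.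

Step 17
Reactants: 29 O-silylated target
Product: 30 target CNP0086724.2
Conditions: TBAF, AcOH (1:1), THF, 0 °C
Reagents that add atoms: none
Why: Fluoride cleavage of the aryl silyl ether is fast at 0 °C, and acetic acid buffers the phenoxide so that neither ester migrates or hydrolyses.

Compound list
1 | ethyl (2-methyl-1,3-dioxolan-2-yl)acetate | CCOC(=O)CC1(C)OCCO1 | starting material
2 | [1-ethoxy-2-(2-methyl-1,3-dioxolan-2-yl)ethoxy]diisobutylalane | CCOC(CC1(C)OCCO1)O[Al](CC(C)C)CC(C)C | intermediate
3 | (2-methyl-1,3-dioxolan-2-yl)acetaldehyde | CC1(CC=O)OCCO1 | intermediate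
4 | trimethylsilylacetylene | C#C[Si](C)(C)C | starting material
5 | diisobutyl[1-(trimethylsilyl)vinyl]alane | C=C([Si](C)(C)C)[Al](CC(C)C)CC(C)C | intermediate
6 | 3-methylcyclopent-2-en-1-one | CC1=CC(=O)CC1 | starting material
7 | (S)-diisobutyl({3-methyl-3-[1-(trimethylsilyl)vinyl]cyclopent-1-en-1-yl}oxy)alane | C[C@]1(C(=C)[Si](C)(C)C)CCC(O[Al](CC(C)C)CC(C)C)=C1 | intermediate
8 | lithium methyl aluminate of enolate 7 | [Li+].C[C@]1(C(=C)[Si](C)(C)C)CCC(O[Al-](C)(CC(C)C)CC(C)C)=C1 | intermediate
9 | (3S)-2-[1-hydroxy-2-(2-methyl-1,3-dioxolan-2-yl)ethyl]-3-methyl-3-[1-(trimethylsilyl)vinyl]cyclopentan-1-one (formed as its aluminate, C5 and C6 undefined) | C[C@]1(C(=C)[Si](C)(C)C)CCC(=O)C1C(O)CC2(C)OCCO2 | intermediate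
10 | methanesulfonate of 9 | C[C@]1(C(=C)[Si](C)(C)C)CCC(=O)C1C(OS(C)(=O)=O)CC2(C)OCCO2 | intermediate
11 | (2E,3S)-3-methyl-2-[2-(2-methyl-1,3-dioxolan-2-yl)ethylidene]-3-[1-(trimethylsilyl)vinyl]cyclopentan-1-one | C[C@]1(C(=C)[Si](C)(C)C)CCC(=O)/C1=C/CC2(C)OCCO2 | intermediate
12 | (1S,2E,3S)-1-isopropyl-3-methyl-2-[2-(2-methyl-1,3-dioxolan-2-yl)ethylidene]-3-[1-(trimethylsilyl)vinyl]cyclopentan-1-ol | C[C@]1(C(=C)[Si](C)(C)C)CC[C@](O)(C(C)C)/C1=C/CC2(C)OCCO2 | intermediate
13 | bicyclic borinane (B–H bridges C6 and the former vinylsilane CH2; C4–O carries BH2) | B3CC([Si](C)(C)C)[C@@]1(C)CC[C@](OB)(C(C)C)[C@@H]1[C@@H]3CC2(C)OCCO2 | intermediate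
14 | (1S,2S,3S)-2-[(1S)-1-hydroxy-2-(2-methyl-1,3-dioxolan-2-yl)ethyl]-3-[2-hydroxy-1-(trimethylsilyl)ethyl]-1-isopropyl-3-methylcyclopentan-1-ol | OCC([Si](C)(C)C)[C@@]1(C)CC[C@](O)(C(C)C)[C@@H]1[C@@H](O)CC2(C)OCCO2 | intermediate
15 | (1S,2S,3R)-2-[(1S)-1-hydroxy-2-(2-methyl-1,3-dioxolan-2-yl)ethyl]-1-isopropyl-3-methyl-3-vinylcyclopentan-1-ol | C=C[C@@]1(C)CC[C@](O)(C(C)C)[C@@H]1[C@@H](O)CC2(C)OCCO2 | intermediate
16 | 1-[(1R,2S,5R)-2-hydroxy-2-isopropyl-5-methyl-5-vinylcyclopentyl]-2-(2-methyl-1,3-dioxolan-2-yl)ethan-1-one | C=C[C@@]1(C)CC[C@](O)(C(C)C)[C@@H]1C(=O)CC2(C)OCCO2 | intermediate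
17 | tetramethylammonium C4-alkoxy(diacetoxy)borohydride of 16 | C=C[C@@]1(C)CC[C@](O[BH-](OC(C)=O)OC(C)=O)(C(C)C)[C@@H]1C(=O)CC2(C)OCCO2.C[N+](C)(C)C | intermediate
18 | (1S,2S,3R)-2-[(1R)-1-hydroxy-2-(2-methyl-1,3-dioxolan-2-yl)ethyl]-1-isopropyl-3-methyl-3-vinylcyclopentan-1-ol | C=C[C@@]1(C)CC[C@](O)(C(C)C)[C@@H]1[C@H](O)CC2(C)OCCO2 | intermediate
19 | 4-hydroxybenzoic acid | OC(=O)c1ccc(O)cc1 | starting material
20 | tert-butyldimethylsilyl 4-(tert-butyldimethylsilyloxy)benzoate | CC(C)(C)[Si](C)(C)OC(=O)c1ccc(O[Si](C)(C)C(C)(C)C)cc1 | intermediate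
21 | 4-(tert-butyldimethylsilyloxy)benzoic acid | OC(=O)c1ccc(O[Si](C)(C)C(C)(C)C)cc1 | intermediate
22 | (1R)-1-[(1S,2S,5R)-2-hydroxy-2-isopropyl-5-methyl-5-vinylcyclopentyl]-2-(2-methyl-1,3-dioxolan-2-yl)ethyl 4-(tert-butyldimethylsilyloxy)benzoate | C=C[C@@]1(C)CC[C@](O)(C(C)C)[C@@H]1[C@H](OC(=O)c2ccc(O[Si](C)(C)C(C)(C)C)cc2)CC3(C)OCCO3 | intermediate
23 | 1,2,4-trioxolane (secondary ozonide) of 22, C10 undefined | O1COOC1[C@@]2(C)CC[C@](O)(C(C)C)[C@@H]2[C@H](OC(=O)c3ccc(O[Si](C)(C)C(C)(C)C)cc3)CC4(C)OCCO4 | intermediate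
24 | (1R)-1-[(1S,2S,5S)-5-formyl-2-hydroxy-2-isopropyl-5-methylcyclopentyl]-2-(2-methyl-1,3-dioxolan-2-yl)ethyl 4-(tert-butyldimethylsilyloxy)benzoate | O=C[C@@]1(C)CC[C@](O)(C(C)C)[C@@H]1[C@H](OC(=O)c2ccc(O[Si](C)(C)C(C)(C)C)cc2)CC3(C)OCCO3 | intermediate
25 | (1R)-1-{(1S,2S,5S)-2-hydroxy-5-[(1S)-1-hydroxyprop-2-en-1-yl]-2-isopropyl-5-methylcyclopentyl}-2-(2-methyl-1,3-dioxolan-2-yl)ethyl 4-(tert-butyldimethylsilyloxy)benzoate | C=C[C@H](O)[C@@]1(C)CC[C@](O)(C(C)C)[C@@H]1[C@H](OC(=O)c2ccc(O[Si](C)(C)C(C)(C)C)cc2)CC3(C)OCCO3 | intermediate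
26 | C10 3-methylbutanoate of 25 (1S,4S,5S,6R,10S) | C=C[C@H](OC(=O)CC(C)C)[C@@]1(C)CC[C@](O)(C(C)C)[C@@H]1[C@H](OC(=O)c2ccc(O[Si](C)(C)C(C)(C)C)cc2)CC3(C)OCCO3 | intermediate
27 | C8 methyl ketone from 26 (1S,4S,5S,6R,10S) | C=C[C@H](OC(=O)CC(C)C)[C@@]1(C)CC[C@](O)(C(C)C)[C@@H]1[C@H](OC(=O)c2ccc(O[Si](C)(C)C(C)(C)C)cc2)CC(C)=O | intermediate
28 | metathesis diene, C8 isopropenyl unit and C10 vinyl carbinyl ester (1S,4S,5S,6R,10S) | C=C[C@H](OC(=O)CC(C)C)[C@@]1(C)CC[C@](O)(C(C)C)[C@@H]1[C@H](OC(=O)c2ccc(O[Si](C)(C)C(C)(C)C)cc2)CC(C)=C | intermediate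
29 | phenol O-tert-butyldimethylsilyl ether of the target | CC1=C[C@H](OC(=O)CC(C)C)[C@@]2(C)CC[C@](O)(C(C)C)[C@@H]2[C@H](OC(=O)c2ccc(O[Si](C)(C)C(C)(C)C)cc2)C1 | intermediate
30 | CNP0086724.2, (1S,4S,5S,6R,10S)-4-hydroxy-6-(4-hydroxybenzoyloxy)-10-(3-methylbutanoyloxy)dauc-8-ene in the numbering above | CC1=C[C@H](OC(=O)CC(C)C)[C@@]2(C)CC[C@](O)(C(C)C)[C@@H]2[C@H](OC(=O)c2ccc(O)cc2)C1 | target

Total step count: 17. Longest linear sequence: 15 (step 1 or 2, steps 3–8, steps 10–17).

Steps most likely to fail

Step 3. Leftover alane and the aluminate may compete for the aldehyde, and the hindered enolate may add sluggishly. DBU may also deprotonate C7 of the product and open the dioxolane by vinylogous β-elimination. The fallback sets out from 6 and 5 and returns at 11. The conjugate addition is run alone, and enolate 7 is captured with Et3SiOTf as the isolable triethylsilyl enol ether F1, which is freed from aluminium residues. MeLi then unmasks a clean lithium enolate of fixed regiochemistry, which is added to 3 at −78 °C. Aldol 9 is isolated and dehydrated in a separate flask through mesylate 10 with Et3N as the only base, giving 11.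

Step 5. External BH3 may reach C5=C6 from the methyl/isopropyl face before the tethered borane does, losing facial control at C5. Alternatively, the alkene flanked by two fully substituted carbons may not react at all. The fallback sets out from 12 and returns at 14.
- The C4 hydroxyl is silylated with ClSiHMe2/Et3N to the dimethylsilyl ether F2.
- Intramolecular hydrosilylation catalysed by Pt2[(CH2=CHSiMe2)2O]3 (5-endo mode) gives the oxasilolane F3. The short O–Si tether lets H reach C5 only from the hydroxyl face.
- Tamao oxidation (H2O2, KF, KHCO3) gives the vinylsilane diol F4.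
- 9-BBN-H followed by H2O2/NaOH then hydroborates the remaining vinylsilane and delivers 14.

Step 12. Facial selectivity at C10 may be poor because the medium and small Felkin groups (ring CH2 and CH3) differ little, and some attack on the aryl ester is possible. The fallback sets out from 25 (as its C10 epimer mixture) and returns at 25. Dess–Martin oxidation gives the vinyl ketone F5. This is reduced under reagent control by Corey–Bakshi–Shibata reduction ((R)-methyl oxazaborolidine, catecholborane, toluene, −78 °C). Quaternary C1 acts as the large substituent and vinyl as the small one, so the 10S alcohol should result.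

Further compounds
F1 | step 3 | (S)-triethyl({3-methyl-3-[1-(trimethylsilyl)vinyl]cyclopent-1-en-1-yl}oxy)silane | C[C@]1(C(=C)[Si](C)(C)C)CCC(O[Si](CC)(CC)CC)=C1
F2 | step 5 | C4 O-dimethylsilyl ether of 12 | C[C@]1(C(=C)[Si](C)(C)C)CC[C@](O[SiH](C)C)(C(C)C)/C1=C/CC2(C)OCCO2
F3 | step 5 | 1,2-oxasilolane bridging O4 and C6 (H5 cis to O4, 6S) | C=C([Si](C)(C)C)[C@@]1(C)CC[C@](O3)(C(C)C)[C@@H]1[C@@H]([Si]3(C)C)CC2(C)OCCO2
F4 | step 5 | (1S,4S,5S,6S)-4,6-diol with intact 1-(trimethylsilyl)vinyl group | C=C([Si](C)(C)C)[C@@]1(C)CC[C@](O)(C(C)C)[C@@H]1[C@@H](O)CC2(C)OCCO2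
F5 | step 12 | C10 vinyl ketone from 25 | C=CC(=O)[C@@]1(C)CC[C@](O)(C(C)C)[C@@H]1[C@H](OC(=O)c2ccc(O[Si](C)(C)C(C)(C)C)cc2)CC3(C)OCCO3
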